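I began with an easy step, a matter of direction: in this flask a dissolved substrate can go one of two ways, onto a coupling partner, which makes target, or onto a target, which makes side product and destroys that target.

solid substrate 0.0020 M; gas 0.25 mM (held); time 12 s

    solid substrate ⇌ dissolved substrate, rate k1*(cs1 - [dissolved substrate]) while solid is left; crystals form when [dissolved substrate] > cs1 (cs1 = 1.3 mM, k1 = 1.7 s⁻¹)
    dissolved substrate + coupling partner ⇌ target (K2 = 86000 L mol⁻¹, k2 = 980 L mol⁻¹ s⁻¹)
    dissolved substrate + target → side product (k3 = 68 L mol⁻¹ s⁻¹)
    gas ⇌ coupling partner, rate k4*(csat - [coupling partner]) (k4 = 1.9 s⁻¹, csat = 0.25 mM)
    target → over-reaction product (k5 = 3.1 × 10⁻⁴ s⁻¹)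

- percentages count the solid substrate that a species holds: one side product counts as two
- solid, in amounts per volume of the solution: solid substrate
- at the start none of coupling partner is dissolved
- at the start none of the solid substrate is in solution
- run time (flask): 12 s

- delta: doubling the dissolution coefficient of step 1, all else as stated
- zeta: doubling the solubility in step 1, all else as stated
- epsilon: doubling the saturation concentration of gas, all else as stated
- beta: doubling the transfer coefficient of step 4, all else as stated

* the target standing at 12 s, as a percentage of the solid substrate charged
* the change that raises the amount of target at 12 s, in percent of the solid substrate charged most ("none" if none brings more than 2 percentage points) (delta / zeta / epsilon / beta / none)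
* amount of target at 12 s, in percent of the solid substrate charged, after epsilon

Both ways carry the same factor of dissolved substrate, so when I divided the coupling rate by the side rate, with the back reaction set aside, dissolved substrate and time dropped out. That left the running ratio kc·B/(ks·P), where kc is 980 L mol⁻¹ s⁻¹, ks is 68 L mol⁻¹ s⁻¹, B is the coupling partner and P is the target. Each side step removes a target, so the target gains (ratio minus one) per side product, and at a given B the gain shrinks as P grows.

I carried one number per flask, a selectivity factor σ, the running ratio with B at csat and P at the whole charge C: σ = kc·csat/(ks·C), which came to 1.80 for the flask. The neighbouring flask looks nearly the same, with 0.0034 M of solid substrate instead of 0.0020 M and the same gas, but its σ is 1.06. So I expected the flask to end with a higher percentage of target than the neighbour, because its σ is larger.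

Epsilon doubled σ to 3.60, while the dissolution coefficient, the solubility and the transfer coefficient do not stand in σ, so I chose epsilon. My hand stopped there, at a ranking without a percentage. The forecast gave 53 %, in a range of 49 % to 57 %, and chose epsilon with 70 %, on the ground that “Doubling csat doubles the gas supply”.

The simulation gave 53.6 % of target in the flask at 12.0 s, and epsilon as the best change, reaching 71.1 %, a gain of 18 percentage points against 4.2 points for beta. The flask then held 35.4 % of its charge in side product. With that moment's reading of 2.28 × 10⁻⁴ M of coupling partner, the running ratio of the flask, the back reaction still set aside, came to 3.06. The neighbouring flask ended at 37.8 % of target, and its 1.78 × 10⁻⁴ M of coupling partner gave, reckoned the same way, a running ratio of 1.99.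

The constants are made up; the rest is arithmetic.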